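**Assumption:** The enantiomer of BINAP that steers the Heck step to the (5S)-dihydrodioxepine 7 is the one used.

## Analysis of the target

The target 16 has one ring, a tetrahydrofuran numbered here O1, C2, C3, C4, C5. C2 carries the 4-hydroxyphenyl group, C3 the acetoxymethyl carbon C3a, and C4 the exocyclic carbinol carbon C4a, which bears an acetate and the 4-methoxyphenyl group; C5 is a CH2. There are four stereocentres: C2 (R), C3 (S) and C4 (R) are contiguous and all-trans, and C4a (S) sits next to C4 outside the ring. The sensitive groups are the C4a acetate (a 4-methoxybenzylic ester that ionises in acid), the C2–O1 bond (a 4-hydroxybenzylic ether) and a free phenol that must coexist with two alkyl acetates. Hydrogenolytic protecting groups are therefore excluded, and the phenol has to be released last under nearly neutral conditions. The difficulty lies in three adjacent ring centres plus an exocyclic centre, of which only C4a is open to direct reagent control, and in two differently oxygenated aryl groups. The strategy rests on the sequence O1–C2(aryl)–C3–C3a. If C3a is at the aldehyde level, C2–C3 is an aldol bond between an aryl oxocarbenium carbon and an enol carbon, and because both are already tied together through O1–C5–C4 they can be stored in a seven-membered vinyl acetal. As the all-trans arrangement is the most stable one, C2 and C3 can be left to thermodynamics, so that only C4 and C4a need a chiral reagent.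

## Retrosynthetic reasoning

**16 back to 14.** The last bonds cut are O–Si at the phenol and the acetyl C–O bond at C4a, giving 15 and then 14. The phenol is unmasked last by fluoride because this leaves both acetates and both benzylic C–O bonds alone. The C4a acetate is put on only after the carbinol centre exists.

**14 back to 13.** The C4a–H bond is cut to the aryl ketone 13. C4a is flanked by an aryl group and a secondary alkyl group, which is the situation a catalyst-controlled ketone reduction handles best. This makes the C4a configuration independent of the ring centres.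

**13 back to 11 (via 12).** The C4a carbonyl is traced to a C=C bond. A ketone at C4a would make C4 acidic and prone to β-elimination of O1 during the earlier steps, whereas an alkenyl group is inert there and can be attached by a Heck reaction. A plain 1-arylvinyl group would be the shortest mask. As an α-alkyl-4-methoxystyrene unit, however, it is a strong π-nucleophile towards an oxocarbenium ion (six-membered Prins closure to a tertiary anisyl cation) and towards traces of acid. The alkene therefore carries a β-ester, which deactivates it and is lost in the cleavage.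

**11 back to 9.** The C3a acetate comes from alcohol 10 and this from aldehyde 9. The acetate is installed before the alkene cleavage so that no free hydroxyl is present to direct or disturb the later reduction.

**9 back to 7 (via 8).** The C2–C3 bond is cut and C2 is reconnected to the aldehyde oxygen, which gives the isomeric 4,5-dihydro-1,3-dioxepine 7. This removes two stereocentres at once: C3 becomes an sp2 enol ether carbon and C2 an acetal carbon whose configuration does not matter. Only C5 of 7 (C4 of the target) remains. The forward reaction must ionise the acetal at the vinyl oxygen, close the five-membered ring through carbon, and equilibrate C2 and C3 to the all-trans isomer.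

**7 back to 4 and 6.** The bond between C5 of the dioxepine and the alkenyl carbon is cut. Forward, an enantioselective Heck reaction of the alkenyl triflate 6 with the symmetric alkene of 4 sets the single catalyst-controlled ring centre and moves the double bond into the enol ether position that the key step needs.

**4, 6 and 2 back to starting materials.** Acetal 4 comes from aldehyde 2 and diol 3, 2 from phenol 1 by silylation, and 6 from β-keto ester 5 by enol triflation. All are one-step operations on commercial materials.

## Alternatives that were turned down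

**Alternative 1:** The C4–C5 bond is cut; C5 comes from a one-carbon oxocarbenium ion and the C4a oxygen from acetate. Forward, a Lewis acid in acetic acid (BF3·OEt2/AcOH) ionises the methoxymethyl ether A2. The styrene carbon C4 attacks the O1=CH2 cation to close the tetrahydrofuran, and acetate captures the anisyl cation at C4a to give the triacetate A1.
- For it: ring, C4 centre and C4a–O bond arise in one step with the right ester already in place, and A1 is one selective aryl-acetate cleavage from 16. On step count after the key step it is clearly stronger than the chosen route (one step against six), and it needs no palladium.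
- Against it: C4a arises by capture of a planar, freely rotating benzylic cation with nothing to enforce (S), and the same cation can re-form from A1 under the conditions. The oxocarbenium ion sits on a homoallylic ether with a benzylic C2, so a 2-oxonia-Cope shift can break the C2–C3 bond and erode both centres. A2 itself needs a separate enantio- and diastereoselective construction of C2 and C3.
- Comparison: the chosen route pays with a longer endgame but sets C4 by asymmetric catalysis, C2 and C3 by thermodynamics and C4a by a chiral reagent on a ketone.

**Alternative 2:** The O1–C5 bond is cut; C4, C5 and the C4a carbon come from a 3-substituted oxetane. Forward, an acid catalyst (chiral phosphoric acid or Sc(OTf)3) lets the C2 hydroxyl of A4 open one oxetane CH2 in a 5-exo-tet closure, giving A3 with the other CH2 released as a primary alcohol.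
- For it: a strain-driven C–O closure under mild conditions, no cationic C–C bond formation, no epimerisable aldehyde, and the C3a acetate is already present. On irreversibility of the C4-setting step it is as strong as or stronger than the Heck step.
- Against it: the two oxetane CH2 groups of A4 are diastereotopic, so the catalyst must override the bias of C2 and C3. The electron-rich benzylic alcohol can ionise at C2 under acid. A3 has neither the aryl group nor the right oxidation level at C4a, so oxidation, aryl addition, re-oxidation and asymmetric reduction follow before the two final steps, and the C4a problem returns unchanged. A4 needs its own asymmetric synthesis of C2 and C3.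
- Comparison: the chosen route brings in the C4a carbon with its aryl group in the same step that sets C4, and needs no separate construction of C2 and C3.

**Alternative 3:** The C3–C4 bond is cut between an enol ether carbon and a styrene carbon tethered through O1. Forward, constant-current anodic oxidation of A6 in an alcohol solvent couples the two alkenes in a five-membered closure. Both cations are trapped by the solvent, giving A5 with a dimethyl acetal at C3a and a methyl ether at C4a as a mixture of C4a epimers.
- For it: the most congested C–C bond is made directly from two unfunctionalised alkenes, both C3a and C4a emerge oxidised, no metal catalyst is used, and A6 has a single stereocentre. On bond-forming economy it is stronger than the chosen route.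
- Against it: C4a is uncontrolled and carries a methyl ether that must be exchanged for an acetate, which in practice means oxidation to ketone 13 and the same reduction as in the chosen route. C3a needs hydrolysis, reduction and acetylation. The ring centres are set kinetically in a radical-cation closure with C2 as the only control element. The anisyl styrene and the silyloxyarene are oxidised at potentials close to or below that of the enol ether, and C2 of A6 is a benzylic and allylic ether that ionises easily.
- Comparison: the chosen route gives the all-trans ring by equilibration and a defined C4a, with an endgame that is no longer.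

Key step: step 5

## Route

Ring numbering O1, C2 (aryl), C3, C4, C5 is used for all tetrahydrofurans. Dioxepines are numbered O1, C2 (acetal), O3, C4, C5, C6, C7.

**Step 1**
Reactants: 1 4-hydroxybenzaldehyde
Product: 2 4-(triisopropylsilyloxy)benzaldehyde
Conditions: iPr3SiCl, imidazole, DMF, rt
Reagents that add atoms: triisopropylsilyl chloride, CC(C)[Si](Cl)(C(C)C)C(C)C
Why: Silylation of a phenol with a silyl chloride and imidazole. The bulky aryl silyl ether should survive the acid of step 2, the palladium/amine of step 4, the Lewis acid of step 5, hydride and ozone, and it is removed by fluoride at the end.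

**Step 2**
Reactants: 2 4-(triisopropylsilyloxy)benzaldehyde; 3 (Z)-but-2-ene-1,4-diol
Product: 4 2-[4-(triisopropylsilyloxy)phenyl]-4,7-dihydro-1,3-dioxepine
Conditions: pyridinium p-toluenesulfonate (cat.), benzene, reflux, Dean–Stark; Et3N quench
Reagents that add atoms: none
Why: Acid-catalysed acetalisation driven by azeotropic removal of water; the cis diol closes the seven-membered ring. The product has a mirror plane through the acetal carbon, so its two alkene carbons are enantiotopic, which is what step 4 exploits.

**Step 3**
Reactants: 5 methyl 3-(4-methoxyphenyl)-3-oxopropanoate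
Product: 6 methyl (Z)-3-(4-methoxyphenyl)-3-(trifluoromethanesulfonyloxy)prop-2-enoate
Conditions: NaH, Et2O, 0 °C; then Tf2O, 0 °C
Reagents that add atoms: trifluoromethanesulfonic anhydride, O=S(=O)(OS(=O)(=O)C(F)(F)F)C(F)(F)F
Why: O-Triflation of the chelated sodium enolate of a β-keto ester, which should give the (Z)-enol triflate. The ester stabilises the triflate against ionisation to an anisyl vinyl cation; the alkene geometry is of no consequence later because this double bond is cleaved in step 8.

**Step 4**
Reactants: 4 2-[4-(triisopropylsilyloxy)phenyl]-4,7-dihydro-1,3-dioxepine (2 equiv); 6 methyl (Z)-3-(4-methoxyphenyl)-3-(trifluoromethanesulfonyloxy)prop-2-enoate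
Product: 7 methyl (E)-3-(4-methoxyphenyl)-3-[(5S)-2-[4-(triisopropylsilyloxy)phenyl]-4,5-dihydro-1,3-dioxepin-5-yl]prop-2-enoate, both epimers at the acetal carbon
Conditions: Pd(OAc)2 (5 mol %), BINAP (10 mol %, enantiomer chosen for the 5S configuration), iPr2NEt, 4 Å molecular sieves, benzene, 50 °C
Reagents that add atoms: none
Why: Enantioselective intermolecular Heck reaction on the cationic pathway: oxidative addition of 6 to zerovalent palladium gives a cationic alkenylpalladium complex whose chiral bisphosphine selects one enantiotopic alkene carbon of 4 for syn carbopalladation, which sets C5. Syn β-hydride elimination can only take a hydrogen of C7, since the hydrogen on C5 is anti to palladium, so the double bond ends as the enol ether C6=C7 and the new centre cannot be eroded by chain walking. The alkene geometry of 6 is retained (the descriptor changes to E by priority only), and the acetal carbon becomes a stereocentre of no consequence.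

**Step 5**
Reactants: 7 methyl (E)-3-(4-methoxyphenyl)-3-[(5S)-2-[4-(triisopropylsilyloxy)phenyl]-4,5-dihydro-1,3-dioxepin-5-yl]prop-2-enoate
Product: 9 methyl (E)-3-[(2R,3R,4S)-3-formyl-2-[4-(triisopropylsilyloxy)phenyl]tetrahydrofuran-4-yl]-3-(4-methoxyphenyl)prop-2-enoate, via ring-opened enol silane oxocarbenium triflate 8 (not isolated)
Conditions: Me3SiOTf (0.2 equiv), 2,6-di-tert-butyl-4-methylpyridine (0.1 equiv), CH2Cl2, −78 °C to −20 °C; Et3N, then aq. NaHCO3
Reagents that add atoms: none
Why: Me3SiOTf silylates the enol ether oxygen O1 of 7 and the C2–O1 acetal bond ionises, because the leaving group is an enol silane and the cation is a 4-silyloxybenzylidene oxocarbenium ion; the two halves of ion pair 8 stay joined through O3–C4–C5 (dioxepine numbering). The enol silane carbon C6 then adds to the oxocarbenium carbon in an intramolecular Mukaiyama aldol, which makes the C2–C3 bond of the tetrahydrofuran, and loss of the silyl group from the new carbonyl oxygen returns the Lewis acid. The closest known reaction type is the Lewis acid mediated [1,3] oxygen-to-carbon rearrangement of cyclic vinyl acetals, here of a 2-aryl-4,5-dihydro-1,3-dioxepine to a tetrahydrofuran-3-carbaldehyde, a relative of the Petasis–Ferrier rearrangement. The one ring is closed in a five-membered 5-(enolexo)-endo-trig mode: the enol C=C bond lies outside the new ring and the C=O+ bond inside it, an endo closure that oxocarbenium ions undergo readily. C3 is set in the bond formation trans to the alkenyl group on the neighbouring C4, the enol silane meeting the cation on the face away from that group, and it stays correctable because it is alpha to the aldehyde. C2 is set under thermodynamic control: on warming, the electron-rich aryl group lets the product return to 8 (retro-aldol or heterolysis of the benzylic C2–O1 bond), so both acetal epimers of 7 and any 2,3-cis aldehyde should drain into the all-trans isomer, whose configuration is dictated by C4 alone. The selectivity the step needs is chemoselectivity for the enol silane over the only other pi system; that alkene is a beta-aryl acrylate whose ester makes it a far weaker nucleophile than the enol silane, and the hindered pyridine removes triflic acid, so neither Prins closure nor alkene protonation should compete. C5 of 7 lies outside the ionising system and is carried unchanged into C4 of 9.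

**Step 6**
Reactants: 9 methyl (E)-3-[(2R,3R,4S)-3-formyl-2-[4-(triisopropylsilyloxy)phenyl]tetrahydrofuran-4-yl]-3-(4-methoxyphenyl)prop-2-enoate
Product: 10 methyl (E)-3-[(2R,3S,4S)-3-(hydroxymethyl)-2-[4-(triisopropylsilyloxy)phenyl]tetrahydrofuran-4-yl]-3-(4-methoxyphenyl)prop-2-enoate
Conditions: NaBH4, THF/MeOH, −20 °C to 0 °C
Reagents that add atoms: none
Why: Chemoselective borohydride reduction of the aldehyde; the β,β-disubstituted enoate and the aryl silyl ether should be untouched at this temperature. This removes the group that makes C3 epimerisable and O1 prone to β-elimination; the C3 descriptor changes by priority only.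

**Step 7**
Reactants: 10 methyl (E)-3-[(2R,3S,4S)-3-(hydroxymethyl)-2-[4-(triisopropylsilyloxy)phenyl]tetrahydrofuran-4-yl]-3-(4-methoxyphenyl)prop-2-enoate
Product: 11 methyl (E)-3-[(2R,3S,4S)-3-(acetoxymethyl)-2-[4-(triisopropylsilyloxy)phenyl]tetrahydrofuran-4-yl]-3-(4-methoxyphenyl)prop-2-enoate
Conditions: Ac2O, pyridine, DMAP (cat.), CH2Cl2, 0 °C to rt
Reagents that add atoms: acetic anhydride, CC(=O)OC(C)=O
Why: Nucleophilic-catalysed acylation of a primary alcohol installs the first acetate of the target. With no free hydroxyl left, step 9 cannot suffer substrate-directed hydride delivery.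

**Step 8**
Reactants: 11 methyl (E)-3-[(2R,3S,4S)-3-(acetoxymethyl)-2-[4-(triisopropylsilyloxy)phenyl]tetrahydrofuran-4-yl]-3-(4-methoxyphenyl)prop-2-enoate
Product: 13 [(2R,3S,4R)-4-(4-methoxybenzoyl)-2-[4-(triisopropylsilyloxy)phenyl]tetrahydrofuran-3-yl]methyl acetate, via ozonide 12 (not isolated)
Conditions: O3/O2, CH2Cl2, −78 °C, stopped at first excess (Sudan Red 7B indicator); then PPh3, −78 °C to rt
Reagents that add atoms: ozone, [O-][O+]=O
Why: Criegee ozonolysis of the only C=C bond gives ozonide 12, which triphenylphosphine reduces to the aryl ketone with loss of the ester-bearing carbon as methyl glyoxylate. The neutral reductive work-up should keep C4, now alpha to the ketone and beta to O1, from epimerising or eliminating; its descriptor changes to R by priority only.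

**Step 9**
Reactants: 13 [(2R,3S,4R)-4-(4-methoxybenzoyl)-2-[4-(triisopropylsilyloxy)phenyl]tetrahydrofuran-3-yl]methyl acetate
Product: 14 [(2R,3S,4R)-4-[(S)-hydroxy(4-methoxyphenyl)methyl]-2-[4-(triisopropylsilyloxy)phenyl]tetrahydrofuran-3-yl]methyl acetate
Conditions: (R)-2-methyl-CBS-oxazaborolidine (0.3 equiv), BH3·SMe2, THF, −20 °C; MeOH quench
Reagents that add atoms: none
Why: Corey–Bakshi–Shibata reduction: the ketone binds the ring boron with the aryl group as the large substituent pointing away from the catalyst, and the borane held on nitrogen delivers hydride to the Re face, the same sense in which the (R)-catalyst turns acetophenone into (S)-1-phenylethanol, so C4a should become (S). Catalyst control is relied on over the bias of the C4 centre; the acetate and the aryl silyl ether are inert to borane at this temperature.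

**Step 10**
Reactants: 14 [(2R,3S,4R)-4-[(S)-hydroxy(4-methoxyphenyl)methyl]-2-[4-(triisopropylsilyloxy)phenyl]tetrahydrofuran-3-yl]methyl acetate
Product: 15 [(2R,3S,4R)-4-[(S)-acetoxy(4-methoxyphenyl)methyl]-2-[4-(triisopropylsilyloxy)phenyl]tetrahydrofuran-3-yl]methyl acetate
Conditions: Ac2O, pyridine, DMAP (cat.), CH2Cl2, 0 °C
Reagents that add atoms: acetic anhydride, CC(=O)OC(C)=O
Why: Acylation at oxygen under basic conditions does not touch the C4a–O bond, so the (S) configuration is retained; acid, which would ionise the 4-methoxybenzylic position, is avoided.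

**Step 11**
Reactants: 15 [(2R,3S,4R)-4-[(S)-acetoxy(4-methoxyphenyl)methyl]-2-[4-(triisopropylsilyloxy)phenyl]tetrahydrofuran-3-yl]methyl acetate
Product: 16 [(2R,3S,4R)-4-[(S)-acetoxy(4-methoxyphenyl)methyl]-2-(4-hydroxyphenyl)tetrahydrofuran-3-yl]methyl acetate
Conditions: Bu4NF, AcOH (1.5 equiv), THF, 0 °C
Reagents that add atoms: none
Why: Fluoride cleaves the aryl O–Si bond, which is far more labile than an alkyl silyl ether would be. Acetic acid buffers fluoride and phenoxide so that the two acetates, the ionisable C4a ester and the benzylic C2–O1 ether should stay intact.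

## Compound list

1 | 4-hydroxybenzaldehyde | O=Cc1ccc(O)cc1 | starting material
2 | 4-(triisopropylsilyloxy)benzaldehyde | O=Cc1ccc(O[Si](C(C)C)(C(C)C)C(C)C)cc1 | intermediate
3 | (Z)-but-2-ene-1,4-diol | OC/C=C\CO | starting material
4 | 2-[4-(triisopropylsilyloxy)phenyl]-4,7-dihydro-1,3-dioxepine | CC(C)[Si](Oc1ccc(C2OCC=CCO2)cc1)(C(C)C)C(C)C | intermediate
5 | methyl 3-(4-methoxyphenyl)-3-oxopropanoate | COC(=O)CC(=O)c1ccc(OC)cc1 | starting material
6 | methyl (Z)-3-(4-methoxyphenyl)-3-(trifluoromethanesulfonyloxy)prop-2-enoate | COC(=O)/C=C(\OS(=O)(=O)C(F)(F)F)c1ccc(OC)cc1 | intermediate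
7 | methyl (E)-3-(4-methoxyphenyl)-3-[(5S)-2-[4-(triisopropylsilyloxy)phenyl]-4,5-dihydro-1,3-dioxepin-5-yl]prop-2-enoate (either acetal epimer) | COc1ccc(/C(=C/C(=O)OC)[C@H]2COC(c3ccc(O[Si](C(C)C)(C(C)C)C(C)C)cc3)OC=C2)cc1 | intermediate (precursor of the key step)
8 | ring-opened ion pair of 7: (Z)-trimethylsilyl enol ether tethered to the 4-(triisopropylsilyloxy)benzylidene oxocarbenium ion, triflate salt | COc1ccc(/C(=C/C(=O)OC)[C@@H](C[O+]=Cc2ccc(O[Si](C(C)C)(C(C)C)C(C)C)cc2)/C=C\O[Si](C)(C)C)cc1.[O-]S(=O)(=O)C(F)(F)F | intermediate (not isolated)
9 | methyl (E)-3-[(2R,3R,4S)-3-formyl-2-[4-(triisopropylsilyloxy)phenyl]tetrahydrofuran-4-yl]-3-(4-methoxyphenyl)prop-2-enoate (all-trans) | COc1ccc(/C(=C/C(=O)OC)[C@H]2CO[C@@H](c3ccc(O[Si](C(C)C)(C(C)C)C(C)C)cc3)[C@@H]2C=O)cc1 | intermediate (product of the key step)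
10 | methyl (E)-3-[(2R,3S,4S)-3-(hydroxymethyl)-2-[4-(triisopropylsilyloxy)phenyl]tetrahydrofuran-4-yl]-3-(4-methoxyphenyl)prop-2-enoate | COc1ccc(/C(=C/C(=O)OC)[C@H]2CO[C@@H](c3ccc(O[Si](C(C)C)(C(C)C)C(C)C)cc3)[C@@H]2CO)cc1 | intermediate
11 | methyl (E)-3-[(2R,3S,4S)-3-(acetoxymethyl)-2-[4-(triisopropylsilyloxy)phenyl]tetrahydrofuran-4-yl]-3-(4-methoxyphenyl)prop-2-enoate | COc1ccc(/C(=C/C(=O)OC)[C@H]2CO[C@@H](c3ccc(O[Si](C(C)C)(C(C)C)C(C)C)cc3)[C@@H]2COC(C)=O)cc1 | intermediate
12 | ozonide of 11: 1,2,4-trioxolane with the 4-methoxyphenyl group and the tetrahydrofuran C4 on one carbon and the methoxycarbonyl group on the other (mixture at the trioxolane carbons) | COc1ccc(C2(OOC(C(=O)OC)O2)[C@H]3CO[C@@H](c4ccc(O[Si](C(C)C)(C(C)C)C(C)C)cc4)[C@@H]3COC(C)=O)cc1 | intermediate (not isolated)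
13 | [(2R,3S,4R)-4-(4-methoxybenzoyl)-2-[4-(triisopropylsilyloxy)phenyl]tetrahydrofuran-3-yl]methyl acetate | COc1ccc(C(=O)[C@H]2CO[C@@H](c3ccc(O[Si](C(C)C)(C(C)C)C(C)C)cc3)[C@@H]2COC(C)=O)cc1 | intermediate
14 | [(2R,3S,4R)-4-[(S)-hydroxy(4-methoxyphenyl)methyl]-2-[4-(triisopropylsilyloxy)phenyl]tetrahydrofuran-3-yl]methyl acetate | COc1ccc([C@@H](O)[C@H]2CO[C@@H](c3ccc(O[Si](C(C)C)(C(C)C)C(C)C)cc3)[C@@H]2COC(C)=O)cc1 | intermediate
15 | [(2R,3S,4R)-4-[(S)-acetoxy(4-methoxyphenyl)methyl]-2-[4-(triisopropylsilyloxy)phenyl]tetrahydrofuran-3-yl]methyl acetate | COc1ccc([C@@H](OC(C)=O)[C@H]2CO[C@@H](c3ccc(O[Si](C(C)C)(C(C)C)C(C)C)cc3)[C@@H]2COC(C)=O)cc1 | intermediate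
16 | [(2R,3S,4R)-4-[(S)-acetoxy(4-methoxyphenyl)methyl]-2-(4-hydroxyphenyl)tetrahydrofuran-3-yl]methyl acetate (CNP0231272.1) | COc1ccc([C@@H](OC(C)=O)[C@H]2CO[C@@H](c3ccc(O)cc3)[C@@H]2COC(C)=O)cc1 | target

## Step count and least certain steps

Total: 11 steps. Longest linear sequence: 10 steps (steps 1, 2, 4, 5, 6, 7, 8, 9, 10, 11); step 3 is a one-step side branch.

**Step 5 (key step).** The most likely failure is incomplete equilibration after the kinetic closure, so that the configuration at C2 stays mixed while longer exposure to the Lewis acid costs material through β-elimination of the β-alkoxy aldehyde. Capture of the cation by the C4 alkenyl group is the second concern and is the reason for the ester on that alkene. Fallback, from 7 back to 10: the contraction is run cold and quenched cold, accepting a mixture of 9 and its C2 epimer, methyl (E)-3-[(2S,3R,4S)-3-formyl-2-[4-(triisopropylsilyloxy)phenyl]tetrahydrofuran-4-yl]-3-(4-methoxyphenyl)prop-2-enoate F1. Reduction with NaBH4 gives the corresponding alcohol, methyl (E)-3-[(2S,3S,4S)-3-(hydroxymethyl)-2-[4-(triisopropylsilyloxy)phenyl]tetrahydrofuran-4-yl]-3-(4-methoxyphenyl)prop-2-enoate F2, together with 10. In these alcohols retro-aldol and β-elimination are no longer possible. C2 alone is then equilibrated with catalytic camphorsulfonic acid in CH2Cl2 by reversible heterolysis of the benzylic C2–O1 bond and five-membered re-closure, which should converge on the all-trans alcohol 10.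

**Step 4.** The most likely failure is insufficient enantiofacial discrimination, possibly together with slow insertion because the cis ester chelates palladium in the alkenylpalladium intermediate. Fallback, from 7 of modest enantiomeric purity back to 14: the material is carried through steps 5 to 9 unchanged. The reagent-controlled reduction of step 9 then turns the minor enantiomer of 13 into a diastereomer of 14, [(2S,3R,4S)-4-[(S)-hydroxy(4-methoxyphenyl)methyl]-2-[4-(triisopropylsilyloxy)phenyl]tetrahydrofuran-3-yl]methyl acetate F3. F3 is removed by chromatography or crystallisation, so that 14 is obtained enantiomerically enriched by diastereomer separation and not by the Heck catalyst alone.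

**Step 9.** The most likely failure is mismatched double stereodifferentiation: the α-branched C4 substituent competes with the aryl group as the large group, or the ring centres oppose the catalyst, giving poor selectivity at C4a. Fallback, from 13 back to 14: 13 is reduced without a chiral reagent (NaBH4, CeCl3, MeOH) and the two C4a epimers are separated as diastereomers. The unwanted [(2R,3S,4R)-4-[(R)-hydroxy(4-methoxyphenyl)methyl]-2-[4-(triisopropylsilyloxy)phenyl]tetrahydrofuran-3-yl]methyl acetate F4 is oxidised back to 13 with Dess–Martin periodinane and recycled, while the (S) epimer is 14.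

**Step 8.** The most likely failure is competing oxidation of the electron-rich arene rings, because the electron-poor trisubstituted enoate reacts slowly with ozone. Fallback, from 11 back to 13: dihydroxylation with OsO4 (cat.) and N-methylmorpholine N-oxide gives the diol, methyl 3-[(2R,3S,4R)-3-(acetoxymethyl)-2-[4-(triisopropylsilyloxy)phenyl]tetrahydrofuran-4-yl]-2,3-dihydroxy-3-(4-methoxyphenyl)propanoate F5. Glycol cleavage of F5 with NaIO4 then gives 13; neither reagent attacks the arenes.

**Step 11.** The most likely failure is partial loss of acetyl groups through the basicity of fluoride and of the liberated phenoxide. Fallback, from 15 back to 16: the desilylation is taken to completion regardless. The crude mixture is exhaustively acetylated (Ac2O, pyridine) to the triacetate, [(2R,3S,4R)-4-[(S)-acetoxy(4-methoxyphenyl)methyl]-2-(4-acetoxyphenyl)tetrahydrofuran-3-yl]methyl acetate F6. The aryl acetate of F6 alone is then removed by aminolysis with pyrrolidine in CH2Cl2, which leaves alkyl acetates intact and gives 16.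

## Further compounds

F1 | step 5 | methyl (E)-3-[(2S,3R,4S)-3-formyl-2-[4-(triisopropylsilyloxy)phenyl]tetrahydrofuran-4-yl]-3-(4-methoxyphenyl)prop-2-enoate (C2 epimer of 9) | COc1ccc(/C(=C/C(=O)OC)[C@H]2CO[C@H](c3ccc(O[Si](C(C)C)(C(C)C)C(C)C)cc3)[C@@H]2C=O)cc1
F2 | step 5 | methyl (E)-3-[(2S,3S,4S)-3-(hydroxymethyl)-2-[4-(triisopropylsilyloxy)phenyl]tetrahydrofuran-4-yl]-3-(4-methoxyphenyl)prop-2-enoate (C2 epimer of 10) | COc1ccc(/C(=C/C(=O)OC)[C@H]2CO[C@H](c3ccc(O[Si](C(C)C)(C(C)C)C(C)C)cc3)[C@@H]2CO)cc1
F3 | step 4 | [(2S,3R,4S)-4-[(S)-hydroxy(4-methoxyphenyl)methyl]-2-[4-(triisopropylsilyloxy)phenyl]tetrahydrofuran-3-yl]methyl acetate | COc1ccc([C@@H](O)[C@@H]2CO[C@H](c3ccc(O[Si](C(C)C)(C(C)C)C(C)C)cc3)[C@H]2COC(C)=O)cc1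
F4 | step 9 | [(2R,3S,4R)-4-[(R)-hydroxy(4-methoxyphenyl)methyl]-2-[4-(triisopropylsilyloxy)phenyl]tetrahydrofuran-3-yl]methyl acetate | COc1ccc([C@H](O)[C@H]2CO[C@@H](c3ccc(O[Si](C(C)C)(C(C)C)C(C)C)cc3)[C@@H]2COC(C)=O)cc1
F5 | step 8 | methyl 3-[(2R,3S,4R)-3-(acetoxymethyl)-2-[4-(triisopropylsilyloxy)phenyl]tetrahydrofuran-4-yl]-2,3-dihydroxy-3-(4-methoxyphenyl)propanoate (diol carbons unassigned) | COc1ccc(C(O)(C(O)C(=O)OC)[C@H]2CO[C@@H](c3ccc(O[Si](C(C)C)(C(C)C)C(C)C)cc3)[C@@H]2COC(C)=O)cc1
F6 | step 11 | [(2R,3S,4R)-4-[(S)-acetoxy(4-methoxyphenyl)methyl]-2-(4-acetoxyphenyl)tetrahydrofuran-3-yl]methyl acetate | COc1ccc([C@@H](OC(C)=O)[C@H]2CO[C@@H](c3ccc(OC(C)=O)cc3)[C@@H]2COC(C)=O)cc1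
A1 | alternative 1 | [(2R,3S,4R)-4-[(S)-acetoxy(4-methoxyphenyl)methyl]-2-(4-acetoxyphenyl)tetrahydrofuran-3-yl]methyl acetate | COc1ccc([C@@H](OC(C)=O)[C@H]2CO[C@@H](c3ccc(OC(C)=O)cc3)[C@@H]2COC(C)=O)cc1
A2 | alternative 1 | 4-[(1R,2S,3E)-2-(acetoxymethyl)-1-(methoxymethoxy)-4-(4-methoxyphenyl)but-3-en-1-yl]phenyl acetate | COCO[C@@H](c1ccc(OC(C)=O)cc1)[C@H](COC(C)=O)/C=C/c1ccc(OC)cc1
A3 | alternative 2 | [(2R,3S,4S)-4-(hydroxymethyl)-2-[4-(triisopropylsilyloxy)phenyl]tetrahydrofuran-3-yl]methyl acetate | OC[C@H]1CO[C@@H](c2ccc(O[Si](C(C)C)(C(C)C)C(C)C)cc2)[C@@H]1COC(C)=O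
A4 | alternative 2 | (2S,3R)-3-hydroxy-2-(oxetan-3-yl)-3-[4-(triisopropylsilyloxy)phenyl]propyl acetate | O[C@@H](c1ccc(O[Si](C(C)C)(C(C)C)C(C)C)cc1)[C@H](COC(C)=O)C1COC1
A5 | alternative 3 | [4-[(2R,3R,4R)-3-(dimethoxymethyl)-4-[methoxy(4-methoxyphenyl)methyl]tetrahydrofuran-2-yl]phenoxy]triisopropylsilane (C4a epimers) | COc1ccc(C(OC)[C@H]2CO[C@@H](c3ccc(O[Si](C(C)C)(C(C)C)C(C)C)cc3)[C@@H]2C(OC)OC)cc1
A6 | alternative 3 | triisopropyl[4-[(1R,2E)-3-methoxy-1-[(E)-3-(4-methoxyphenyl)prop-2-enyloxy]prop-2-enyl]phenoxy]silane | CO/C=C/[C@@H](OC/C=C/c1ccc(OC)cc1)c1ccc(O[Si](C(C)C)(C(C)C)C(C)C)cc1
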